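all flasks: reagent 0.325 M
- spring: substrate 0.12 M; free catalyst 30 mM; run made earlier
- midnight: substrate 0.50 M; free catalyst 30 mM; run made earlier
- noon: substrate 0.25 M; free catalyst 15 mM; run made earlier
- flask: substrate 0.25 M; free catalyst 30 mM

| run | time / h | product / % |
|---|---|---|
| spring | 0.417 | 45.0 |
| spring | 0.667 | 72.0 |
| spring | 1.00 | 94.5 |
| spring | 2.00 | 99.6 |
| spring | 3.00 | 99.6 |
| spring | 5.00 | 100.2 |
| midnight | 0.833 | 23.3 |
| midnight | 1.50 | 38.4 |
| midnight | 2.50 | 53.8 |
| midnight | 3.00 | 58.3 |
| midnight | 4.00 | 62.8 |
| midnight | 5.00 | 63.9 |
| noon | 0.417 | 10.4 |
| noon | 0.667 | 20.0 |
| noon | 1.33 | 37.5 |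
| noon | 2.50 | 67.0 |
| noon | 5.00 | 99.3 |

(readings scatter by 0.5 percentage points)

- the earlier runs were read with a standard deviation of 0.5 percentage points
- what has gone from substrate into another species counts as reacted, even if it can come back
- no earlier run changes the charge of reagent; that part of a forecast is a guess

1. apparent order in reagent when 20% of the substrate are converted (percent change of the rate of making product for one percent more reagent charged)
2. apparent order in free catalyst when 20% of the substrate are converted (percent change of the rate of making product for one percent more free catalyst charged)

**Early times.** Early on, substrate that has gone into another species counts as reacted, though it is not product. In the flask, let φ be the free catalyst charged over the substrate that must react to reach 20%. It is 0.600, the share of that mark covered by one substrate bound per catalyst, with no product made.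

**Reading φ.** The spring run makes product at 0.129 M/h up to its first reading. At that rate, turnover in the flask would need 0.386 h to reach the mark. With φ at 0.600, my reckoning instead places the flask's mark inside the start-up, the pre-steady state. Noon's catalyst charge gives φ = 0.300, lower than the flask's, so more catalyst moves the mark towards binding. I therefore put the flask's catalyst order below 1, without a figure.

**One number?** It is not enough. The spring run has φ = 1.25 and the midnight run 0.300, yet their first readings give 0.129 M/h and 0.140 M/h. No run changes the reagent, so φ gives me no reagent order.

**The forecast.** It gives 0.5 in reagent and 1 in free catalyst: “Halving the catalyst halves the rate”. On catalyst, my reckoning differs.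

**The flask.** The flask gives 0.78 in reagent and −2.9 in free catalyst.

    catalyst intermediate E → free catalyst + product (k = 0.0134 /s)
    catalyst intermediate C ⇌ catalyst intermediate D (K = 2.30, k = 0.0149 /s)
    catalyst intermediate A ⇌ catalyst intermediate B (K = 8.75, k = 0.0169 /s)
    substrate ⇌ dormant form (K = 0.389, k = 0.00810 /s)
    catalyst intermediate D ⇌ by-product + catalyst intermediate E (K = 0.538 M, k = 0.00535 /s)
    reagent + catalyst intermediate B ⇌ catalyst intermediate C (K = 2.72 /M, k = 0.371 /M/s)
    substrate + free catalyst → catalyst intermediate A (k = 0.612 /M/s)

The flask reaches the mark after 0.262 min, far sooner than the 0.386 h reckoned from the spring rate, with product then forming at 9.45 × 10⁻⁵ M/h. φ times the mark, 12.0% of the substrate charged, is what one substrate per catalyst can hold; at 0.400 h the flask's free catalyst stands at 1.83%, and its substrate, product and dormant form leave 11.8% of the substrate charged on the catalyst intermediates. For the noon run, φ = 0.300 puts that hold at 6.00% of its substrate charged.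

The numbers in the tables were generated by integration from invented constants, and the scatter is random.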